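**Retrosynthetic overview**
1. The strategy rests on the C5 hydroxyl and the C6 benzoyl group of the benzene ring (C1 OMe, C2 prenyl, C3 OH, C4 prenyl, C5 OH, C6 C(=O)Ph). They form an ortho-hydroxyaryl ketone whose carbonyl-bearing carbon sits next to the C1 methoxy.
2. Last disconnection: the MOM ether on the C3 oxygen (22 ⇒ 23).
3. Key disconnection: the C5–O and C6–C(=O) bonds, made together by insertion of the C5≡C6 aryne from ortho-silylaryl triflate 18 into the C–O bond of benzoic acid 19.
4. 18 comes from bromodiol 12 by O-silylation, Br–Li exchange, retro-Brook shift of silicon from the C5 oxygen to C6, triflation and MOM capping of the C3 oxygen. 12 comes from 5-methoxyresorcinol 1 by bis-MOM protection and three directed ortho metalations (prenyl at C4, prenyl at C2, bromine at C6).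
5. No ring is formed in the route: the benzene ring of 1 is carried through and the phenyl ring arrives with 19.

Key step: step 9

Remark: the target has no stereocentre, so no stereocontrol is needed; "prenyl" means 3-methylbut-2-en-1-yl, and ring positions C1–C6 are numbered as in line 1 of the overview.

**Route**

Step 1
Reactants: 1 5-methoxyresorcinol
Product: 2 1-methoxy-3,5-bis(methoxymethoxy)benzene
Conditions: NaH (2.4 equiv), MOMCl (2.4 equiv), DMF, 0 °C → rt
Reagents that add atoms: chloromethyl methyl ether, COCCl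
Why: Williamson O-alkylation of both phenoxides with the hard electrophile MOMCl should give the bis-MOM ether, whose acetal oxygens then direct the ring metalations.

Step 2
Reactants: 2 1-methoxy-3,5-bis(methoxymethoxy)benzene; 3 prenyl bromide
Product: 6 5-methoxy-1,3-bis(methoxymethoxy)-2-(3-methylbut-2-en-1-yl)benzene, via aryllithium 4 (not isolated), via arylcopper 5 (not isolated)
Conditions: n-BuLi (1.05 equiv), TMEDA, THF, 0 °C; CuI (1.1 equiv), −78 → −40 °C; 3 (1.3 equiv), −78 °C → rt
Reagents that add atoms: none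
Why: Directed ortho metalation should occur at the position flanked by both MOM ethers, the most strongly coordinated site, and transmetalation to copper steers the allylic substitution of prenyl bromide to the SN2 product with the linear prenyl group.

Step 3
Reactants: 6 5-methoxy-1,3-bis(methoxymethoxy)-2-(3-methylbut-2-en-1-yl)benzene; 3 prenyl bromide
Product: 9 1-methoxy-3,5-bis(methoxymethoxy)-2,4-bis(3-methylbut-2-en-1-yl)benzene, via aryllithium 7 (not isolated), via arylcopper 8 (not isolated)
Conditions: n-BuLi (1.05 equiv), TMEDA, THF, −20 → 0 °C; CuI (1.1 equiv), −78 → −40 °C; 3 (1.3 equiv), −78 °C → rt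
Reagents that add atoms: none
Why: The two remaining ring C–H positions of 6 are equivalent and each lies between OMe and OMOM, so directed ortho metalation can give only one aryllithium, and oxygen-assisted ring deprotonation should outpace removal of a benzylic–allylic prenyl proton before the copper-mediated SN2 prenylation.

Step 4
Reactants: 9 1-methoxy-3,5-bis(methoxymethoxy)-2,4-bis(3-methylbut-2-en-1-yl)benzene
Product: 11 1-bromo-2-methoxy-4,6-bis(methoxymethoxy)-3,5-bis(3-methylbut-2-en-1-yl)benzene, via aryllithium 10 (not isolated)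
Conditions: n-BuLi (1.1 equiv), TMEDA, THF, −20 → 0 °C; BrCCl2CCl2Br (1.2 equiv), −78 °C → rt
Reagents that add atoms: 1,2-dibromo-1,1,2,2-tetrachloroethane, ClC(Cl)(Br)C(Cl)(Cl)Br
Why: Directed ortho metalation at the last ring C–H (C6, between OMe and OMOM) followed by bromine transfer from a halogen donor that does not add to the prenyl alkenes should place bromine at C6.

Step 5
Reactants: 11 1-bromo-2-methoxy-4,6-bis(methoxymethoxy)-3,5-bis(3-methylbut-2-en-1-yl)benzene
Product: 12 4-bromo-5-methoxy-2,6-bis(3-methylbut-2-en-1-yl)benzene-1,3-diol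
Conditions: conc. HCl (cat.), MeOH, 40 °C
Reagents that add atoms: none
Why: Acid-catalysed acetal exchange with methanol removes both MOM groups, and dilute acid at this temperature should leave the prenyl groups uncyclized and the aryl bromide intact.

Step 6
Reactants: 12 4-bromo-5-methoxy-2,6-bis(3-methylbut-2-en-1-yl)benzene-1,3-diol
Product: 13 [4-bromo-5-methoxy-2,6-bis(3-methylbut-2-en-1-yl)-1,3-phenylene]bis(oxy)bis(trimethylsilane)
Conditions: HMDS (3 equiv, neat), 80 °C; evaporate, use crude
Reagents that add atoms: hexamethyldisilazane, C[Si](C)(C)N[Si](C)(C)C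
Why: Silyl transfer from HMDS to both phenols with loss of ammonia gives the bis(trimethylsilyl) ether without salts or aqueous work-up.

Step 7
Reactants: 13 [4-bromo-5-methoxy-2,6-bis(3-methylbut-2-en-1-yl)-1,3-phenylene]bis(oxy)bis(trimethylsilane)
Product: 17 3-hydroxy-5-methoxy-2,4-bis(3-methylbut-2-en-1-yl)-6-(trimethylsilyl)phenyl trifluoromethanesulfonate, via aryllithium 14 (not isolated), via lithium phenoxide 15 (not isolated), via silyl ether triflate 16 (not isolated)
Conditions: n-BuLi (1.1 equiv), THF, −100 → −78 °C; Tf2O (1.2 equiv), −100 → −78 °C; then 1 M aq. HCl, THF, 0 °C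
Reagents that add atoms: trifluoromethanesulfonic anhydride, O=S(=O)(OS(=O)(=O)C(F)(F)F)C(F)(F)F
Why: Br–Li exchange at C6 triggers a retro-Brook 1,3-shift of silicon that is possible only from the adjacent C5 oxygen, so the two oxygens are told apart, the freed C5 phenoxide is triflated, and brief dilute acid hydrolyses the remaining C3 silyl ether without touching the C–Si bond or the triflate.

Step 8
Reactants: 17 3-hydroxy-5-methoxy-2,4-bis(3-methylbut-2-en-1-yl)-6-(trimethylsilyl)phenyl trifluoromethanesulfonate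
Product: 18 3-methoxy-5-(methoxymethoxy)-4,6-bis(3-methylbut-2-en-1-yl)-2-(trimethylsilyl)phenyl trifluoromethanesulfonate
Conditions: MOMCl (2 equiv), iPr2NEt (3 equiv), CH2Cl2, 0 → 40 °C
Reagents that add atoms: chloromethyl methyl ether, COCCl
Why: O-alkylation of the C3 phenol under fluoride-free amine-base conditions caps the only free nucleophile without triggering aryne formation from the silyl triflate.

Step 9
Reactants: 18 3-methoxy-5-(methoxymethoxy)-4,6-bis(3-methylbut-2-en-1-yl)-2-(trimethylsilyl)phenyl trifluoromethanesulfonate; 19 benzoic acid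
Product: 22 [2-hydroxy-6-methoxy-4-(methoxymethoxy)-3,5-bis(3-methylbut-2-en-1-yl)phenyl](phenyl)methanone, via aryne 20 (not isolated), via arylcesium 21 (not isolated)
Conditions: 19 (1.0 equiv), CsF (4 equiv), THF, 125 °C, sealed tube; aq. NH4Cl work-up
Reagents that add atoms: none
Why: Fluoride attacks the C6 silicon and triflate leaves from C5 to give aryne 20; benzoate adds through oxygen to C5, and the C6 aryl anion 21 attacks the neighbouring ester carbonyl through a four-membered benzoxete alkoxide that opens to the phenoxide of ketone 22, so the C5–O and C6–C(=O) bonds form in one operation. The closest known reaction type is the insertion of arynes from ortho-silylaryl triflates into the C–O bond of carboxylic acids with CsF in hot THF, which gives ortho-hydroxyaryl ketones and has been run with 3-methoxybenzyne. No ring is closed and no stereocentre is formed. The step needs regioselectivity (oxygen at C5, acyl at C6), and the C1 methoxy secures it: its inductive pull distorts the aryne so that C5 is the more electrophilic end and the negative charge develops at C6 beside the oxygen, which should outweigh the small steric bias of the C4 prenyl group. Acyl transfer must also beat protonation of the aryl anion, which the high temperature, the excess of CsF and the use of only one equivalent of acid favour. The C3 oxygen is capped as a MOM ether so that no phenoxide competes for the aryne, and capture of the aryne by the C4 prenyl alkene would need a strained small-ring geometry.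

Step 10
Reactants: 22 [2-hydroxy-6-methoxy-4-(methoxymethoxy)-3,5-bis(3-methylbut-2-en-1-yl)phenyl](phenyl)methanone
Product: 23 [2,4-dihydroxy-6-methoxy-3,5-bis(3-methylbut-2-en-1-yl)phenyl](phenyl)methanone
Conditions: conc. HCl (cat.), MeOH, rt → 40 °C
Reagents that add atoms: none
Why: Acid-catalysed acetal exchange with methanol frees the C3 hydroxyl, and the mild acid strength and temperature are chosen so that the prenyl groups should not cyclize onto the flanking phenols.

**Compound list**
1 | 5-methoxyresorcinol (5-methoxybenzene-1,3-diol) | COc1cc(O)cc(O)c1 | starting material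
2 | 1-methoxy-3,5-bis(methoxymethoxy)benzene | COCOc1cc(OC)cc(OCOC)c1 | intermediate
3 | prenyl bromide (1-bromo-3-methylbut-2-ene) | CC(C)=CCBr | starting material
4 | [4-methoxy-2,6-bis(methoxymethoxy)phenyl]lithium | [Li]c1c(OCOC)cc(OC)cc1OCOC | intermediate
5 | [4-methoxy-2,6-bis(methoxymethoxy)phenyl]copper | [Cu]c1c(OCOC)cc(OC)cc1OCOC | intermediate
6 | 5-methoxy-1,3-bis(methoxymethoxy)-2-(3-methylbut-2-en-1-yl)benzene | COCOc1cc(OC)cc(OCOC)c1CC=C(C)C | intermediate
7 | [6-methoxy-2,4-bis(methoxymethoxy)-3-(3-methylbut-2-en-1-yl)phenyl]lithium | [Li]c1c(OC)cc(OCOC)c(CC=C(C)C)c1OCOC | intermediate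
8 | [6-methoxy-2,4-bis(methoxymethoxy)-3-(3-methylbut-2-en-1-yl)phenyl]copper | [Cu]c1c(OC)cc(OCOC)c(CC=C(C)C)c1OCOC | intermediate
9 | 1-methoxy-3,5-bis(methoxymethoxy)-2,4-bis(3-methylbut-2-en-1-yl)benzene | COc1cc(OCOC)c(CC=C(C)C)c(OCOC)c1CC=C(C)C | intermediate
10 | [2-methoxy-4,6-bis(methoxymethoxy)-3,5-bis(3-methylbut-2-en-1-yl)phenyl]lithium | COc1c([Li])c(OCOC)c(CC=C(C)C)c(OCOC)c1CC=C(C)C | intermediate
11 | 1-bromo-2-methoxy-4,6-bis(methoxymethoxy)-3,5-bis(3-methylbut-2-en-1-yl)benzene | COc1c(Br)c(OCOC)c(CC=C(C)C)c(OCOC)c1CC=C(C)C | intermediate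
12 | 4-bromo-5-methoxy-2,6-bis(3-methylbut-2-en-1-yl)benzene-1,3-diol | COc1c(Br)c(O)c(CC=C(C)C)c(O)c1CC=C(C)C | intermediate
13 | [4-bromo-5-methoxy-2,6-bis(3-methylbut-2-en-1-yl)-1,3-phenylene]bis(oxy)bis(trimethylsilane) | COc1c(Br)c(O[Si](C)(C)C)c(CC=C(C)C)c(O[Si](C)(C)C)c1CC=C(C)C | intermediate
14 | [2-methoxy-3,5-bis(3-methylbut-2-en-1-yl)-4,6-bis(trimethylsilyloxy)phenyl]lithium | COc1c([Li])c(O[Si](C)(C)C)c(CC=C(C)C)c(O[Si](C)(C)C)c1CC=C(C)C | intermediate
15 | lithium 5-methoxy-2,4-bis(3-methylbut-2-en-1-yl)-6-(trimethylsilyl)-3-(trimethylsilyloxy)phenoxide | COc1c([Si](C)(C)C)c([O-])c(CC=C(C)C)c(O[Si](C)(C)C)c1CC=C(C)C.[Li+] | intermediate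
16 | 5-methoxy-2,4-bis(3-methylbut-2-en-1-yl)-6-(trimethylsilyl)-3-(trimethylsilyloxy)phenyl trifluoromethanesulfonate | COc1c([Si](C)(C)C)c(OS(=O)(=O)C(F)(F)F)c(CC=C(C)C)c(O[Si](C)(C)C)c1CC=C(C)C | intermediate
17 | 3-hydroxy-5-methoxy-2,4-bis(3-methylbut-2-en-1-yl)-6-(trimethylsilyl)phenyl trifluoromethanesulfonate | COc1c([Si](C)(C)C)c(OS(=O)(=O)C(F)(F)F)c(CC=C(C)C)c(O)c1CC=C(C)C | intermediate
18 | 3-methoxy-5-(methoxymethoxy)-4,6-bis(3-methylbut-2-en-1-yl)-2-(trimethylsilyl)phenyl trifluoromethanesulfonate | COc1c(CC=C(C)C)c(OCOC)c(CC=C(C)C)c(OS(=O)(=O)C(F)(F)F)c1[Si](C)(C)C | intermediate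
19 | benzoic acid | OC(=O)c1ccccc1 | starting material
20 | 3-methoxy-5-(methoxymethoxy)-4,6-bis(3-methylbut-2-en-1-yl)-1,2-didehydrobenzene (aryne) | COC1=C(CC=C(C)C)C(OCOC)=C(CC=C(C)C)C#C1 | intermediate
21 | [2-(benzoyloxy)-6-methoxy-4-(methoxymethoxy)-3,5-bis(3-methylbut-2-en-1-yl)phenyl]cesium | COc1c([Cs])c(OC(=O)c2ccccc2)c(CC=C(C)C)c(OCOC)c1CC=C(C)C | intermediate
22 | [2-hydroxy-6-methoxy-4-(methoxymethoxy)-3,5-bis(3-methylbut-2-en-1-yl)phenyl](phenyl)methanone | COCOc1c(CC=C(C)C)c(O)c(C(=O)c2ccccc2)c(OC)c1CC=C(C)C | intermediate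
23 | [2,4-dihydroxy-6-methoxy-3,5-bis(3-methylbut-2-en-1-yl)phenyl](phenyl)methanone | COc1c(CC=C(C)C)c(O)c(CC=C(C)C)c(O)c1C(=O)c1ccccc1 | target

**Step count**
Total step count: 10. Longest linear sequence: 10 steps (1 → 23); 3 and 19 are purchased.

**Steps most likely to fail**

1. Step 9 (aryne insertion). The C6 aryl anion may be protonated before acyl transfer, so that the reaction stops at the aryl benzoate. Crowding by the C4 prenyl group may erode the methoxy-controlled regioselectivity. The aryne may also be consumed by the neighbouring prenyl alkene. Fallback, setting out from 11 and returning at 23: Br–Li exchange on 11 (n-BuLi, THF, −78 °C) regenerates aryllithium 10, which is added to benzaldehyde to give racemic [2-methoxy-4,6-bis(methoxymethoxy)-3,5-bis(3-methylbut-2-en-1-yl)phenyl](phenyl)methanol F1. Oxidation of this doubly benzylic alcohol with Dess–Martin periodinane in CH2Cl2 should give [2-methoxy-4,6-bis(methoxymethoxy)-3,5-bis(3-methylbut-2-en-1-yl)phenyl](phenyl)methanone F2. Removal of both MOM groups (cat. HCl, MeOH, 40 °C) then gives 23.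

2. Step 7 (retro-Brook shift and triflation). n-BuLi may attack the O–Si bonds in competition with Br–Li exchange. The silyl migration into the crowded C6 position may be incomplete. Triflation of the phenoxide flanked by SiMe3 and prenyl may be slow enough for Tf2O to attack the alkenes. Fallback, setting out from 9 and returning at 18, with the C–Si bond made by carbamate-directed metalation instead of silyl migration: cat. HCl in MeOH converts 9 into 5-methoxy-2,4-bis(3-methylbut-2-en-1-yl)benzene-1,3-diol F3. ClC(O)NEt2 with K2CO3 in MeCN should acylate the less hindered C5 hydroxyl, which has one free ortho position, to give 3-hydroxy-5-methoxy-2,4-bis(3-methylbut-2-en-1-yl)phenyl diethylcarbamate F4. MOMCl with iPr2NEt caps the C3 hydroxyl to give 5-methoxy-3-(methoxymethoxy)-2,4-bis(3-methylbut-2-en-1-yl)phenyl diethylcarbamate F5. s-BuLi with TMEDA in THF at −78 °C lithiates C6 between carbamate and OMe to give [2-(diethylcarbamoyloxy)-6-methoxy-4-(methoxymethoxy)-3,5-bis(3-methylbut-2-en-1-yl)phenyl]lithium F6, and TMSCl at −78 °C gives 3-methoxy-5-(methoxymethoxy)-4,6-bis(3-methylbut-2-en-1-yl)-2-(trimethylsilyl)phenyl diethylcarbamate F7. LiAlH4 in THF cleaves the carbamate to 3-methoxy-5-(methoxymethoxy)-4,6-bis(3-methylbut-2-en-1-yl)-2-(trimethylsilyl)phenol F8, and Tf2O with pyridine in CH2Cl2 at 0 °C gives 18.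

3. Step 4 (third metalation). The base may remove a benzylic–allylic proton of a prenyl group instead of the crowded C6–H, which would lead to side-chain bromination or alkene migration, or the metalation may be incomplete. Fallback, setting out from 2 and returning at 11, in which every aryllithium comes from Br–Li exchange at −78 °C and no prenyl group meets a strong base at higher temperature: NBS (3.1 equiv) in MeCN should give 1,3,5-tribromo-2-methoxy-4,6-bis(methoxymethoxy)benzene F9. One equivalent of n-BuLi in THF at −78 °C should exchange the bromine between the two MOM ethers, where the aryllithium is chelated twice, to give [3,5-dibromo-4-methoxy-2,6-bis(methoxymethoxy)phenyl]lithium F10. CuI gives [3,5-dibromo-4-methoxy-2,6-bis(methoxymethoxy)phenyl]copper F11, and 3 gives 1,3-dibromo-2-methoxy-4,6-bis(methoxymethoxy)-5-(3-methylbut-2-en-1-yl)benzene F12. A second equivalent of n-BuLi exchanges one of the two equivalent bromines to give [3-bromo-2-methoxy-4,6-bis(methoxymethoxy)-5-(3-methylbut-2-en-1-yl)phenyl]lithium F13. CuI gives [3-bromo-2-methoxy-4,6-bis(methoxymethoxy)-5-(3-methylbut-2-en-1-yl)phenyl]copper F14, and 3 gives 11.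

**Further compounds**
F1 | step 9 | [2-methoxy-4,6-bis(methoxymethoxy)-3,5-bis(3-methylbut-2-en-1-yl)phenyl](phenyl)methanol (racemic) | COc1c(C(O)c2ccccc2)c(OCOC)c(CC=C(C)C)c(OCOC)c1CC=C(C)C
F2 | step 9 | [2-methoxy-4,6-bis(methoxymethoxy)-3,5-bis(3-methylbut-2-en-1-yl)phenyl](phenyl)methanone | COc1c(C(=O)c2ccccc2)c(OCOC)c(CC=C(C)C)c(OCOC)c1CC=C(C)C
F3 | step 7 | 5-methoxy-2,4-bis(3-methylbut-2-en-1-yl)benzene-1,3-diol | COc1cc(O)c(CC=C(C)C)c(O)c1CC=C(C)C
F4 | step 7 | 3-hydroxy-5-methoxy-2,4-bis(3-methylbut-2-en-1-yl)phenyl diethylcarbamate | CCN(CC)C(=O)Oc1cc(OC)c(CC=C(C)C)c(O)c1CC=C(C)C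
F5 | step 7 | 5-methoxy-3-(methoxymethoxy)-2,4-bis(3-methylbut-2-en-1-yl)phenyl diethylcarbamate | CCN(CC)C(=O)Oc1cc(OC)c(CC=C(C)C)c(OCOC)c1CC=C(C)C
F6 | step 7 | [2-(diethylcarbamoyloxy)-6-methoxy-4-(methoxymethoxy)-3,5-bis(3-methylbut-2-en-1-yl)phenyl]lithium | CCN(CC)C(=O)Oc1c([Li])c(OC)c(CC=C(C)C)c(OCOC)c1CC=C(C)C
F7 | step 7 | 3-methoxy-5-(methoxymethoxy)-4,6-bis(3-methylbut-2-en-1-yl)-2-(trimethylsilyl)phenyl diethylcarbamate | CCN(CC)C(=O)Oc1c([Si](C)(C)C)c(OC)c(CC=C(C)C)c(OCOC)c1CC=C(C)C
F8 | step 7 | 3-methoxy-5-(methoxymethoxy)-4,6-bis(3-methylbut-2-en-1-yl)-2-(trimethylsilyl)phenol | COc1c(CC=C(C)C)c(OCOC)c(CC=C(C)C)c(O)c1[Si](C)(C)C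
F9 | step 4 | 1,3,5-tribromo-2-methoxy-4,6-bis(methoxymethoxy)benzene | COc1c(Br)c(OCOC)c(Br)c(OCOC)c1Br
F10 | step 4 | [3,5-dibromo-4-methoxy-2,6-bis(methoxymethoxy)phenyl]lithium | COc1c(Br)c(OCOC)c([Li])c(OCOC)c1Br
F11 | step 4 | [3,5-dibromo-4-methoxy-2,6-bis(methoxymethoxy)phenyl]copper | COc1c(Br)c(OCOC)c([Cu])c(OCOC)c1Br
F12 | step 4 | 1,3-dibromo-2-methoxy-4,6-bis(methoxymethoxy)-5-(3-methylbut-2-en-1-yl)benzene | COc1c(Br)c(OCOC)c(CC=C(C)C)c(OCOC)c1Br
F13 | step 4 | [3-bromo-2-methoxy-4,6-bis(methoxymethoxy)-5-(3-methylbut-2-en-1-yl)phenyl]lithium | COc1c(Br)c(OCOC)c(CC=C(C)C)c(OCOC)c1[Li]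
F14 | step 4 | [3-bromo-2-methoxy-4,6-bis(methoxymethoxy)-5-(3-methylbut-2-en-1-yl)phenyl]copper | COc1c(Br)c(OCOC)c(CC=C(C)C)c(OCOC)c1[Cu]
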